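**Plan**
Cuts: lactone E at O–C21 and C18–C19. Lactone D at O11–C14, C12–C13 and C13–CH3. Pyrrolidine A at C2–C3 and C1–C9a. Azepane B at C6–C7 and N4–C9a. Ring C keeps its five carbons and loses C10–ethyl and C9–C8.
Enabling feature: C9a is the spiro α-tertiary amine carbon shared by rings A, B and C, and it lies β to the oxygen-bearing C11. N4–C9a–C12–C11–O is therefore a masked vinylogous amide. C1 and C2 are bare CH2 groups, so ring A equals an azomethine ylide C9a=N4(+)–C3(−) plus an ethylene equivalent.
Forward order: ring C (cyclopentenedione monoacetal), ethylation and allylation, enaminone, ring B (metathesis, H2), ring A ((3+2), sulfone then removed), ring D (aldol, reduction, methylation), ring E (acyl coupling, reduction). The glycinate ester carbon that stabilises the ylide stays in the target as C18.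
Stereochemistry: C10 comes from a catalytic asymmetric conjugate addition, and C9 is set trans to it. C9a and C3 come from the cycloaddition (face fixed by the ring B bridge, C3 by the dipole shape). C12 comes from an aldol on the face left open by the N4·BF3 adduct, and C11 from hydride attack anti to ethyl and C13. C13 comes from convex-face methylation, C20 is bought in, and C18 comes from a Felkin–Anh reduction.

Key step: step 6

Numbering and faces:
- N4 is the nitrogen, and C1–C3 are the carbons of ring A (C3 bears lactone E).
- C5–C9 are the carbons of ring B, and C9a is the spiro carbon.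
- Ring C is C9a, C9, C10 (ethyl), C11 (O), C12.
- Lactone D is C11–O–C14(=O)–C13–C12.
- Lactone E is C18–C19–C20(CH3)–C21(=O)–O.
- β is the face of ring C that carries N4 and C8. α is the face that carries ethyl, O11, C13 and C1.
- The target is (3S,9R,9aR,10R,11R,12S,13S,18S,20S).

Assumption: the (S,R,R)-phosphoramidite is taken, by analogy with simple cycloalkenones, to deliver ethyl to the face that gives 6. If the sense of induction is opposite, the (R,S,S)-ligand is used.
Remark: C1 in 16 and C13 in 19–23 are drawn without configuration, because these centres are erased in step 7 and reset in step 11.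

Step 1
Reactants: 1 cyclopent-4-ene-1,3-dione
Product: 2 8,8-dimethyl-6,10-dioxaspiro[4.5]dec-3-en-2-one
Conditions: 2,2-dimethylpropane-1,3-diol (1.0 equiv), p-TsOH (cat.), toluene, reflux, Dean–Stark
Reagents that add atoms: 2,2-dimethylpropane-1,3-diol, OCC(C)(C)CO
Why: Acid-catalysed acetalisation stops after one carbonyl because the first acetal removes the mutual activation of the two enedione carbonyls and only one equivalent of diol is offered, and no stereocentre is formed.

Step 2
Reactants: 2 8,8-dimethyl-6,10-dioxaspiro[4.5]dec-3-en-2-one; 3 diethylzinc; 4 allyl acetate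
Product: 6 (3R,4R)-3-allyl-4-ethyl-8,8-dimethyl-6,10-dioxaspiro[4.5]decan-2-one, via ethylzinc enolate 5 (not isolated)
Conditions: Cu(OTf)2 (2 mol %), (S,R,R)-phosphoramidite from (S)-BINOL and bis[(R)-1-phenylethyl]amine (4 mol %), 3 (1.2 equiv), toluene, −40 °C; then Pd(PPh3)4 (4 mol %), 4 (1.5 equiv), 0 °C
Reagents that add atoms: none
Why: Copper-catalysed asymmetric conjugate addition of Et2Zn sets C10 under control of the chiral ligand, and the zinc enolate 5 is allylated through a π-allylpalladium complex (Tsuji–Trost type) on the face anti to the new ethyl group, which sets C9 trans.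

Step 3
Reactants: 7 allylamine; 8 tert-butyl bromoacetate
Product: 9 tert-butyl N-allylglycinate
Conditions: 7 (3 equiv), K2CO3, MeCN, 0 °C → rt
Reagents that add atoms: none
Why: SN2 N-alkylation in which the excess of amine suppresses double alkylation, and no stereocentre is formed.

Step 4
Reactants: 6 (3R,4R)-3-allyl-4-ethyl-8,8-dimethyl-6,10-dioxaspiro[4.5]decan-2-one; 9 tert-butyl N-allylglycinate
Product: 10 tert-butyl N-allyl-N-[(4R,5R)-5-allyl-4-ethyl-3-oxocyclopent-1-en-1-yl]glycinate
Conditions: camphorsulfonic acid (10 mol %), toluene, 90 °C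
Reagents that add atoms: none
Why: Enaminone (vinylogous amide) formation from a β-keto acetal, in which the amine condenses at the only free carbonyl (C9a), the enamine expels the acetal and the water from the first event hydrolyses the oxocarbenium ion, so that nitrogen ends up on C9a only while C9 and C10 stay untouched and trans is in any case the stable arrangement.

Step 5
Reactants: 10 tert-butyl N-allyl-N-[(4R,5R)-5-allyl-4-ethyl-3-oxocyclopent-1-en-1-yl]glycinate
Product: 12 tert-butyl 2-[(5aR,6R)-6-ethyl-7-oxo-2,3,4,5,5a,6-hexahydrocyclopenta[b]azepin-1(7H)-yl]acetate, via ring-closed tetrahydroazepine 11 (not isolated)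
Conditions: second-generation Grubbs catalyst (H2IMes)(PCy3)Cl2Ru=CHPh (5 mol %), ClCH2CH2Cl, 45 °C; then H2 (7 bar), 70 °C
Reagents that add atoms: none
Why: Ring-closing metathesis closes the seven-membered ring B at C6=C7 (the vinylogous amide nitrogen does not bind ruthenium), and the ruthenium residue under H2 saturates only this isolated alkene (tandem metathesis–hydrogenation), with no new stereocentre.

Step 6
Reactants: 12 tert-butyl 2-[(5aR,6R)-6-ethyl-7-oxo-2,3,4,5,5a,6-hexahydrocyclopenta[b]azepin-1(7H)-yl]acetate; 13 phenyl vinyl sulfone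
Product: 16 C1-phenylsulfonyl A/B/C tricyclic enol ether ester, via O-silyl iminium triflate 14 (not isolated), via azomethine ylide 15 (not isolated)
Conditions: TIPSOTf (1.15 equiv), CH2Cl2, −20 °C; then 13 (3 equiv), i-Pr2NEt (1.3 equiv, slow addition), −20 °C → rt
Reagents that add atoms: triisopropylsilyl triflate, CC(C)[Si](OS(=O)(=O)C(F)(F)F)(C(C)C)C(C)C
Why: Proposed new method: TIPSOTf silylates the carbonyl oxygen of the vinylogous amide N4–C9a=C12–C11=O to give the 3-silyloxyallylidene ammonium salt 14, i-Pr2NEt then removes the C3–H that is flanked by cationic N4 and the ester, and the resulting ester-stabilised azomethine ylide 15 (C9a=N4(+)–C3(−)) adds suprafacially to phenyl vinyl sulfone, making C2–C3 and C1–C9a in one thermally allowed [π4s+π2s] event. The closest known reaction types are the release of azomethine ylides from O-acylated or O-sulfonylated vinylogous amides by desilylation of an N–CH2SiMe3 group with phenyl vinyl sulfone as the trap, and the base-induced formation of ester-stabilised ylides from N-(alkoxycarbonylmethyl)iminium salts; only their combination is new. Ring A closes as a concerted (3+2) cycloaddition in which both new σ-bonds lie in the ring (in the stepwise limit a Michael addition of C3 followed by a 5-endo-trig Mannich closure onto C9a). C9a is set by approach of the sulfone to the α face, because the C5–C8 tetramethylene bridge that starts at the β-oriented C8 on C9 covers the β face of the planar dipole; C3 is set by the dipole geometry, since ring B holds C9 and C5 cis about C9a=N4 and so puts C12 in the inside position, which leaves only the outside position at C3 for the ester and places it cis to C9 in ring A. The step needs site-selective deprotonation (C3–H, not C9–H or C10–H) and 1,3-periselectivity but no regio- or endo/exo-selectivity: C3–H is the only doubly activated proton while the amidinium-like charge delocalisation of 14 keeps C9–H and C10–H weakly acidic, the ring-fixed s-trans array N4=C9a–C12=C11 rules out 1,5-electrocyclisation, and both the position (C1 or C2) and the configuration of the sulfonyl group are erased in step 7. The silyl activator is not wasted, since it leaves C11=C12 as a regiodefined enol ether for step 8.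

Step 7
Reactants: 16 C1-phenylsulfonyl A/B/C tricyclic enol ether ester
Product: 17 A/B/C tricyclic enol ether ester (C1 and C2 both CH2)
Conditions: 6% Na(Hg), Na2HPO4, MeOH–THF, −20 °C
Reagents that add atoms: none
Why: Reductive desulfonylation by single-electron transfer replaces C–SO2Ph by C–H, merges all sulfone isomers into one compound and is buffered so that the ester-bearing C3 is not epimerised.

Step 8
Reactants: 17 A/B/C tricyclic enol ether ester; 18 ethyl glyoxylate
Product: 19 C12 glyoxylate aldol adduct (C11 ketone)
Conditions: BF3·OEt2 (2.5 equiv), CH2Cl2, −78 °C; then 18 (3 equiv), −78 °C; aq NaHCO3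
Reagents that add atoms: none
Why: Mukaiyama aldol addition at the regiodefined enol ether carbon C12, in which the excess BF3 binds N4, whose lone pair points over the β face of C12, so that glyoxylate attacks the α face and C13 ends up α (cis to C1), while the carbinol configuration at C13 is irrelevant.

Step 9
Reactants: 19 C12 glyoxylate aldol adduct (C11 ketone)
Product: 21 α-hydroxy lactone D tricycle tert-butyl ester, via C11 carbinol 20 (not isolated)
Conditions: LiBH(s-Bu)3 (L-Selectride, 2.5 equiv), THF, −78 → 0 °C; AcOH
Reagents that add atoms: none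
Why: Substrate-controlled ketone reduction by a bulky hydride from the β face, anti to both flanking α substituents (ethyl on C10, side chain on C12), puts O11 on the α face, and the alkoxide closes the cis-fused γ-lactone D by 5-exo-trig acyl substitution.

Step 10
Reactants: 21 α-hydroxy lactone D tricycle tert-butyl ester
Product: 23 C13-O-triethylsilyl lactone D amino acid, via bis-silyl derivative 22 (not isolated)
Conditions: Et3SiOTf (3.5 equiv), 2,6-lutidine (5 equiv), CH2Cl2, 0 °C → rt; then pH 6 phosphate buffer–THF
Reagents that add atoms: triethylsilyl triflate, CC[Si](CC)(CC)OS(=O)(=O)C(F)(F)F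
Why: The silyl triflate–lutidine pair silylates the C13 hydroxyl and at the same time turns the tert-butyl ester into a silyl ester (loss of isobutene) that is hydrolysed on work-up, and no stereocentre changes.

Step 11
Reactants: 23 C13-O-triethylsilyl lactone D amino acid
Product: 24 C13-methyl C13-O-triethylsilyl lactone D amino acid
Conditions: LiN(i-Pr)2 (3 equiv), THF–DMPU, −78 °C; MeI (1.5 equiv), −78 → −40 °C; AcOH
Reagents that add atoms: iodomethane, CI
Why: Alkylation of a cis-fused bicyclic lactone enolate, in which the carboxylate formed first shields C3–H from deprotonation and MeI attacks planar C13 from the convex (exo) face because the concave face is closed by C1 and the ethyl group, which gives methyl exo and oxygen endo as in the target.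

Step 12
Reactants: 24 C13-methyl C13-O-triethylsilyl lactone D amino acid
Product: 25 S-ethyl thioester of 24
Conditions: EtSH (5 equiv), EDC·HCl, DMAP (cat.), CH2Cl2, 0 °C → rt
Reagents that add atoms: ethanethiol, CCS
Why: Carbodiimide (Steglich-type) thioesterification, in which the tertiary N4 cannot form an oxazolone, so that C3 keeps its configuration.

Step 13
Reactants: 25 S-ethyl thioester of 24; 26 (R)-(3-methoxy-2-methyl-3-oxopropyl)zinc bromide
Product: 27 C18 keto ester
Conditions: 26 (BrZnCH2CH(CH3)CO2CH3, 0.5 M in THF, 3 equiv), PdCl2(PPh3)2 (10 mol %), toluene, rt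
Reagents that add atoms: none
Why: Fukuyama coupling (palladium-catalysed acylation of an alkylzinc halide by a thioester) forms C18–C19 without touching the lactone, the silyl ether or the C20 stereocentre, which is brought in by 26.

Step 14
Reactants: 27 C18 keto ester
Product: 30 CNP0260919.3, via hydroxy ester 28 (not isolated), via O-silyl bislactone 29 (not isolated)
Conditions: LiBH(s-Bu)3 (1.2 equiv), THF, −78 °C; AcOH, → rt; then HF·pyridine, THF, 0 °C → rt
Reagents that add atoms: none
Why: Felkin–Anh reduction of the α-amino ketone (hydride anti to the C3–N4 bond) gives the syn amino alcohol (18S), whose alkoxide lactonises onto the methyl ester to ring E with the C20 methyl cis to C3, and fluoride then frees the C13 hydroxyl.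

**Compound list**
1 | cyclopent-4-ene-1,3-dione | O=C1C=CC(=O)C1 | starting material
2 | 8,8-dimethyl-6,10-dioxaspiro[4.5]dec-3-en-2-one | O=C1C=CC2(C1)OCC(C)(C)CO2 | intermediate
3 | diethylzinc | CC[Zn]CC | starting material
4 | allyl acetate | C=CCOC(C)=O | starting material
5 | ethylzinc enolate (C9=C9a enolate, ethyl on C10 α) | CC[C@H]1C2(OCC(C)(C)CO2)CC(O[Zn]CC)=C1 | intermediate
6 | (3R,4R)-3-allyl-4-ethyl-8,8-dimethyl-6,10-dioxaspiro[4.5]decan-2-one (allyl β, ethyl α) | CC[C@H]1C2(OCC(C)(C)CO2)CC(=O)[C@@H]1CC=C | intermediate
7 | allylamine | C=CCN | starting material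
8 | tert-butyl bromoacetate | BrCC(=O)OC(C)(C)C | starting material
9 | tert-butyl N-allylglycinate | C=CCNCC(=O)OC(C)(C)C | intermediate
10 | tert-butyl N-allyl-N-[(4R,5R)-5-allyl-4-ethyl-3-oxocyclopent-1-en-1-yl]glycinate | CC[C@H]1C(=O)C=C(N(CC=C)CC(=O)OC(C)(C)C)[C@@H]1CC=C | intermediate
11 | ring-closed tetrahydroazepine (B/C enaminone with C6=C7) | CC[C@H]1C(=O)C=C2N(CC(=O)OC(C)(C)C)CC=CC[C@H]12 | intermediate
12 | tert-butyl 2-[(5aR,6R)-6-ethyl-7-oxo-2,3,4,5,5a,6-hexahydrocyclopenta[b]azepin-1(7H)-yl]acetate (B/C vinylogous amide) | CC[C@H]1C(=O)C=C2N(CC(=O)OC(C)(C)C)CCCC[C@H]12 | intermediate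
13 | phenyl vinyl sulfone | C=CS(=O)(=O)c1ccccc1 | starting material
14 | O-silyl iminium triflate (C11–OTIPS, C11=C12, C9a=N4 cation) | CC[C@H]1C(O[Si](C(C)C)(C(C)C)C(C)C)=CC2=[N+](CC(=O)OC(C)(C)C)CCCC[C@H]12.[O-]S(=O)(=O)C(F)(F)F | intermediate
15 | azomethine ylide (C9a=N4(+)–C3(−), ester on C3) | CC[C@H]1C(O[Si](C(C)C)(C(C)C)C(C)C)=CC2=[N+]([CH-]C(=O)OC(C)(C)C)CCCC[C@H]12 | intermediate
16 | C1-phenylsulfonyl A/B/C tricyclic enol ether ester (N4 β and C1 α on C9a, CO2t-Bu on C3 cis to C9, C11=C12 TIPS enol ether, C1 epimers) | CC[C@H]1C(O[Si](C(C)C)(C(C)C)C(C)C)=C[C@]23C(S(=O)(=O)c4ccccc4)C[C@@H](C(=O)OC(C)(C)C)N2CCCC[C@H]13 | intermediate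
17 | A/B/C tricyclic enol ether ester, (3S,9R,9aR,10R) | CC[C@H]1C(O[Si](C(C)C)(C(C)C)C(C)C)=C[C@]23CC[C@@H](C(=O)OC(C)(C)C)N2CCCC[C@H]13 | intermediate
18 | ethyl glyoxylate | CCOC(=O)C=O | starting material
19 | C12 glyoxylate aldol adduct (C11 ketone, CH(OH)CO2Et on C12 α, C13 epimers) | CC[C@H]1C(=O)[C@@H](C(O)C(=O)OCC)[C@]23CC[C@@H](C(=O)OC(C)(C)C)N2CCCC[C@H]13 | intermediate
20 | C11 carbinol (O11 α, before lactonisation) | CC[C@H]1[C@@H](O)[C@@H](C(O)C(=O)OCC)[C@]23CC[C@@H](C(=O)OC(C)(C)C)N2CCCC[C@H]13 | intermediate
21 | α-hydroxy lactone D tricycle tert-butyl ester (lactone cis-fused on the α face, C13 epimers) | CC[C@H]1[C@H]2OC(=O)C(O)[C@H]2[C@]23CC[C@@H](C(=O)OC(C)(C)C)N2CCCC[C@H]13 | intermediate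
22 | bis-silyl derivative (C13–OSiEt3 and C3–CO2SiEt3) | CC[C@H]1[C@H]2OC(=O)C(O[Si](CC)(CC)CC)[C@H]2[C@]23CC[C@@H](C(=O)O[Si](CC)(CC)CC)N2CCCC[C@H]13 | intermediate
23 | C13-O-triethylsilyl lactone D amino acid (C13 epimers) | CC[C@H]1[C@H]2OC(=O)C(O[Si](CC)(CC)CC)[C@H]2[C@]23CC[C@@H](C(=O)O)N2CCCC[C@H]13 | intermediate
24 | C13-methyl C13-O-triethylsilyl lactone D amino acid (methyl exo, oxygen endo) | CC[C@H]1[C@H]2OC(=O)[C@@](C)(O[Si](CC)(CC)CC)[C@H]2[C@]23CC[C@@H](C(=O)O)N2CCCC[C@H]13 | intermediate
25 | S-ethyl thioester of 24 | CC[C@H]1[C@H]2OC(=O)[C@@](C)(O[Si](CC)(CC)CC)[C@H]2[C@]23CC[C@@H](C(=O)SCC)N2CCCC[C@H]13 | intermediate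
26 | (R)-(3-methoxy-2-methyl-3-oxopropyl)zinc bromide | Br[Zn]C[C@H](C)C(=O)OC | starting material
27 | C18 keto ester (C3–C(=O)–CH2–CH(CH3)–CO2CH3) | CC[C@H]1[C@H]2OC(=O)[C@@](C)(O[Si](CC)(CC)CC)[C@H]2[C@]23CC[C@@H](C(=O)C[C@H](C)C(=O)OC)N2CCCC[C@H]13 | intermediate
28 | hydroxy ester (18S carbinol, syn to N4) | CC[C@H]1[C@H]2OC(=O)[C@@](C)(O[Si](CC)(CC)CC)[C@H]2[C@]23CC[C@@H]([C@@H](O)C[C@H](C)C(=O)OC)N2CCCC[C@H]13 | intermediate
29 | O-silyl bislactone (target with C13–OSiEt3) | CC[C@H]1[C@H]2OC(=O)[C@@](C)(O[Si](CC)(CC)CC)[C@H]2[C@]23CC[C@@H]([C@@H]4C[C@H](C)C(=O)O4)N2CCCC[C@H]13 | intermediate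
30 | CNP0260919.3, (3S,9R,9aR,10R,11R,12S,13S,18S,20S) | CC[C@H]1[C@H]2OC(=O)[C@@](C)(O)[C@H]2[C@]23CC[C@@H]([C@@H]4C[C@H](C)C(=O)O4)N2CCCC[C@H]13 | target

**Count**
Total steps: 14. Longest linear sequence: 13 steps (steps 1, 2 and 4–14).

**Steps most likely to fail**

Step 6. What may go wrong:
- Deprotonation of 14 at C9 or C10 instead of C3 would scramble the two existing stereocentres by way of an aminosilyloxycyclopentadiene. It would also divert material into Diels–Alder or Michael trapping by the sulfone.
- The cycloaddition at the fully substituted C9a may be sluggish.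

The fallback sets out from 12 and comes back at 16. It releases the dipole by loss of a silyl group instead of a proton, which is the established way of unmasking such ylides. Kinetic enolisation of the glycinate CH2 of 12 with LiN(SiMe3)2 in THF at −78 °C, followed by trapping with Me3SiCl, should give the O-trimethylsilyl ketene acetal F1. Treatment of F1 and 13 with TIPSOTf in CH2Cl2, with a catalytic amount of Bu4N[Ph3SiF2] if needed, silylates O11. The onium salt then gives up its trimethylsilyl group to triflate, so ylide 15 forms in a flask that holds no amine base. Cycloaddition then gives 16.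

Step 8. What may go wrong:
- Facial selectivity at C12 may be poor if N4 is not fully tied up by boron.
- The aldol 19 may undergo retro-aldol cleavage or dehydration.

The fallback sets out from 17 and comes back at 23. It delivers hydrogen, not carbon, last to C12.
- Aldol condensation of 17 with 18 (BF3·OEt2, then MsCl and Et3N) gives the alkylidene keto ester F2.
- Hydrogenation (H2, Pd/C, EtOAc) from the open β face gives the saturated keto diester F3, with the side chain α.
- LiBH(s-Bu)3 gives the C13-unsubstituted lactone F4.
- Et3SiOTf with 2,6-lutidine gives the lactone amino acid F5.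
- Treatment of F5 with LiN(i-Pr)2 (3 equiv), then 2-(phenylsulfonyl)-3-phenyloxaziridine (Davis hydroxylation), then Et3SiCl in the same flask gives 23.

Step 11. What may go wrong:
- Enolisation of the poorly soluble lithium carboxylate may be incomplete.
- C3–H may be removed in competition.
- N4 may be methylated.
- Alkylation may be slow as the silyloxy group is pushed into the concave face.

The fallback sets out from 17 and comes back at 24. It brings the methyl group in with the electrophile. Mukaiyama aldol addition of 17 to ethyl pyruvate (BF3·OEt2, CH2Cl2, −78 °C, monodentate activation) gives the tertiary aldol F6. LiBH(s-Bu)3 gives the C13-methyl hydroxy lactone ester F7, and Et3SiOTf with 2,6-lutidine gives 24. C13 is then set in an open transition state, so a separation of C13 epimers may be needed.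

**Further compounds**
F1 | step 6 | O-trimethylsilyl ketene acetal of 12 (alkene geometry not defined) | CC[C@H]1C(=O)C=C2N(C=C(O[Si](C)(C)C)OC(C)(C)C)CCCC[C@H]12
F2 | step 8 | alkylidene keto ester (C12=C13H–CO2Et, alkene geometry not defined) | CC[C@H]1C(=O)C(=CC(=O)OCC)[C@]23CC[C@@H](C(=O)OC(C)(C)C)N2CCCC[C@H]13
F3 | step 8 | saturated keto diester (CH2CO2Et on C12 α) | CC[C@H]1C(=O)[C@@H](CC(=O)OCC)[C@]23CC[C@@H](C(=O)OC(C)(C)C)N2CCCC[C@H]13
F4 | step 8 | C13-unsubstituted lactone (tert-butyl ester) | CC[C@H]1[C@H]2OC(=O)C[C@H]2[C@]23CC[C@@H](C(=O)OC(C)(C)C)N2CCCC[C@H]13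
F5 | step 8 | lactone amino acid (C13 unsubstituted) | CC[C@H]1[C@H]2OC(=O)C[C@H]2[C@]23CC[C@@H](C(=O)O)N2CCCC[C@H]13
F6 | step 11 | tertiary aldol from ethyl pyruvate | CC[C@H]1C(=O)[C@@H]([C@](C)(O)C(=O)OCC)[C@]23CC[C@@H](C(=O)OC(C)(C)C)N2CCCC[C@H]13
F7 | step 11 | C13-methyl hydroxy lactone ester | CC[C@H]1[C@H]2OC(=O)[C@@](C)(O)[C@H]2[C@]23CC[C@@H](C(=O)OC(C)(C)C)N2CCCC[C@H]13
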